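**Plan**

1. Ring B is traced back from the phenol to a racemic 6-methoxycyclohex-2-enone, which is cut at C1'–C2' (aldol) and C4'–C5' (Michael) into methoxyacetone and a vinyl ketone on C2 of the chromone.
2. The feature that allows this: on ring B the free 3'-OH lies beside the 4'-OMe, and these two carbons are the C3' ketone and the methoxy-bearing C4' of that cyclohexenone, with C1' para to the methoxy group, so the phenol needs no protecting group.
3. The vinyl ketone is cut at C1'–C6' (vinyl Grignard on a Weinreb amide); ring C is cut at O1–C2 and C2–C3 (diethyl oxalate) and at C4–C4a (Friedel–Crafts acylation of 1,2,3-trimethoxybenzene).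
4. Forward: ring A is bought, ring C is closed in step 2, the C1'/C6'/C5' side chain is completed in steps 3 and 4, ring B is closed in step 5 and aromatised in step 6.
5. Stereochemistry: the target has no stereocentre; the only one made on the way (C4' in 13, 14 and 15) is racemic and is erased in step 6.

Key step: step 5

Remark: ring B atoms are numbered C1' (bonded to C2 of the chromone) to C6' in all intermediates, and every chiral intermediate is handled as a racemate.

**Route**

Step 1
Reactants: 1 1,2,3-trimethoxybenzene; 2 methoxyacetyl chloride
Product: 4 1-(2-hydroxy-3,4-dimethoxyphenyl)-2-methoxyethan-1-one, via the trimethoxyphenyl ketone 3 (not isolated)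
Conditions: AlCl3 (3 equiv), Et2O, 0 °C to rt; then 2 M HCl
Reagents that add atoms: none
Why: Friedel–Crafts acylation should occur at C4 of 1, para to a terminal methoxy group, and AlCl3 chelated between the new carbonyl and the neighbouring methoxy oxygen then cleaves only that ortho methyl ether, as is usual for ortho-methoxyaryl ketones, while the aliphatic methyl ether of the side chain is a poorer leaving group and should stay.

Step 2
Reactants: 4 1-(2-hydroxy-3,4-dimethoxyphenyl)-2-methoxyethan-1-one; 5 diethyl oxalate
Product: 7 ethyl 3,7,8-trimethoxy-4-oxo-4H-chromene-2-carboxylate, via the diketo ester 6 (not isolated)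
Conditions: NaOEt (4 equiv), (CO2Et)2 (3 equiv), EtOH, 0 °C to reflux; then conc. HCl, EtOH, reflux
Reagents that add atoms: none
Why: Crossed Claisen condensation of the ketone enolate (at the methoxy-bearing CH2) with non-enolisable diethyl oxalate gives 6, and acid-catalysed addition of the phenol to the new 2-oxo group followed by loss of water closes ring C, which is the standard chromone-2-carboxylate synthesis.

Step 3
Reactants: 7 ethyl 3,7,8-trimethoxy-4-oxo-4H-chromene-2-carboxylate
Product: 8 N,3,7,8-tetramethoxy-N-methyl-4-oxo-4H-chromene-2-carboxamide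
Conditions: MeNH(OMe)·HCl (3 equiv), AlMe3 (3 equiv), CH2Cl2, 0 °C to rt; then 1 M HCl
Reagents that add atoms: N,O-dimethylhydroxylamine hydrochloride, CNOC.Cl
Why: Weinreb amidation of an ester: the aluminium amide made from AlMe3 and the amine salt attacks the ester carbonyl, which the electron-poor pyranone activates, while the C4 carbonyl, a vinylogous ester, should be left alone.

Step 4
Reactants: 8 N,3,7,8-tetramethoxy-N-methyl-4-oxo-4H-chromene-2-carboxamide; 9 vinylmagnesium bromide
Product: 11 3,7,8-trimethoxy-2-(prop-2-enoyl)-4H-chromen-4-one, via the magnesium chelate 10 (not isolated)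
Conditions: CH2=CHMgBr (1.2 equiv), THF, −78 to −40 °C; inverse quench into cold 1 M HCl
Reagents that add atoms: none
Why: Weinreb ketone synthesis: the five-membered N-methoxy chelate 10 persists at low temperature so that only one vinyl group is transferred, the amide reacts ahead of the vinylogous-ester C4 carbonyl, and the cold acidic inverse quench protonates the released N,O-dimethylhydroxylamine before it can add to the new enone.

Step 5
Reactants: 11 3,7,8-trimethoxy-2-(prop-2-enoyl)-4H-chromen-4-one; 12 methoxyacetone
Product: 15 racemic 3,7,8-trimethoxy-2-(4-methoxy-3-oxocyclohex-1-en-1-yl)-4H-chromen-4-one, via the Michael adduct 13 (not isolated), via the aldol 14 (not isolated)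
Conditions: 12 (5 equiv), pyrrolidine (30 mol%), AcOH (30 mol%), toluene, 0 °C to rt; then 80 °C
Reagents that add atoms: none
Why: Pyrrolidine converts 12 into its more substituted, methoxy-bearing enamine, whose oxygenated carbon adds to the terminal CH2 of the vinyl ketone (C4'–C5'), and hydrolysis gives diketone 13 and returns the amine. The methyl ketone of 13 then reacts through its CH3-side enamine with the strongly electrophilic chromonyl ketone (C1'–C2'), and aldol 14 loses water on warming to give the enone conjugated with ring C. The closest known reaction type is the enamine variant of the Robinson annulation of a ketone with an aryl vinyl ketone, and the donor regiochemistry follows the amine-catalysed aldol and Mannich reactions of methoxyacetone, which run through the oxygenated carbon. Ring B closes by a 6-(enolendo)-exo-trig aldol, the only closure of 13 that does not give a four-membered ring. The new stereocentre C4' has no controlling element (achiral amine, racemic product) and needs none, because it becomes sp2 in step 6. The step needs Michael addition at the OCH2 and not the CH3 carbon of 12, which the methoxy group secures by stabilising and activating the enamine on that side, and attack at the vinyl terminus and not at the pyranone, which is secured by the unsubstituted β-carbon of the enone while C2 of ring C is fully substituted and flanked by the 3-methoxy group.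

Step 6
Reactants: 15 racemic 3,7,8-trimethoxy-2-(4-methoxy-3-oxocyclohex-1-en-1-yl)-4H-chromen-4-one
Product: 17 diplotrin B, via the cyclohexadienone 16 (not isolated)
Conditions: Pd(OCOCF3)2 (5 mol%), 2-(dimethylamino)pyridine (10 mol%), TsOH·H2O (20 mol%), O2 (1 atm), DMSO, 80 °C
Reagents that add atoms: none
Why: Aerobic dehydrogenation catalysed by divalent palladium: palladation at the α'-carbon C4' and β-hydride elimination toward C5' give the cross-conjugated dienone 16, which tautomerises at once to the phenol, while O2 reoxidises the zerovalent palladium; this is the known conversion of 3-arylcyclohexenones into meta-arylphenols.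

**Compound list**

1 | 1,2,3-trimethoxybenzene | COc1cccc(OC)c1OC | starting material
2 | methoxyacetyl chloride | COCC(Cl)=O | starting material
3 | 2-methoxy-1-(2,3,4-trimethoxyphenyl)ethan-1-one | COCC(=O)c1ccc(OC)c(OC)c1OC | intermediate (not isolated)
4 | 1-(2-hydroxy-3,4-dimethoxyphenyl)-2-methoxyethan-1-one | COCC(=O)c1ccc(OC)c(OC)c1O | intermediate
5 | diethyl oxalate | CCOC(=O)C(=O)OCC | starting material
6 | ethyl 4-(2-hydroxy-3,4-dimethoxyphenyl)-3-methoxy-2,4-dioxobutanoate (racemic, present as its enolate) | CCOC(=O)C(=O)C(OC)C(=O)c1ccc(OC)c(OC)c1O | intermediate (not isolated)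
7 | ethyl 3,7,8-trimethoxy-4-oxo-4H-chromene-2-carboxylate | CCOC(=O)c1oc2c(OC)c(OC)ccc2c(=O)c1OC | intermediate
8 | N,3,7,8-tetramethoxy-N-methyl-4-oxo-4H-chromene-2-carboxamide | CON(C)C(=O)c1oc2c(OC)c(OC)ccc2c(=O)c1OC | intermediate
9 | vinylmagnesium bromide | C=C[Mg]Br | starting material
10 | bromomagnesium 1-[methoxy(methyl)amino]-1-(3,7,8-trimethoxy-4-oxo-4H-chromen-2-yl)prop-2-en-1-olate (tetrahedral adduct, racemic) | C=CC(O[Mg]Br)(N(C)OC)c1oc2c(OC)c(OC)ccc2c(=O)c1OC | intermediate (not isolated)
11 | 3,7,8-trimethoxy-2-(prop-2-enoyl)-4H-chromen-4-one | C=CC(=O)c1oc2c(OC)c(OC)ccc2c(=O)c1OC | intermediate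
12 | methoxyacetone (1-methoxypropan-2-one) | COCC(C)=O | starting material
13 | 4-methoxy-1-(3,7,8-trimethoxy-4-oxo-4H-chromen-2-yl)hexane-1,5-dione (racemic) | CC(=O)C(OC)CCC(=O)c1oc2c(OC)c(OC)ccc2c(=O)c1OC | intermediate (not isolated)
14 | 2-(1-hydroxy-4-methoxy-3-oxocyclohexyl)-3,7,8-trimethoxy-4H-chromen-4-one (racemic, both diastereomers) | COC1CCC(O)(c2oc3c(OC)c(OC)ccc3c(=O)c2OC)CC1=O | intermediate (not isolated)
15 | 3,7,8-trimethoxy-2-(4-methoxy-3-oxocyclohex-1-en-1-yl)-4H-chromen-4-one (racemic) | COC1CCC(c2oc3c(OC)c(OC)ccc3c(=O)c2OC)=CC1=O | intermediate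
16 | 3,7,8-trimethoxy-2-(4-methoxy-3-oxocyclohexa-1,4-dien-1-yl)-4H-chromen-4-one | COC1=CCC(c2oc3c(OC)c(OC)ccc3c(=O)c2OC)=CC1=O | intermediate (not isolated)
17 | diplotrin B, 2-(3-hydroxy-4-methoxyphenyl)-3,7,8-trimethoxy-4H-chromen-4-one | COc1ccc(-c2oc3c(OC)c(OC)ccc3c(=O)c2OC)cc1O | target

**Summary**

Total step count: 6. Longest linear sequence: 6 steps (1 to 17).

**Steps most likely to fail**

Step 5. The Michael addition may run through the methyl-side enamine of 12. The secondary amine may also be consumed by conjugate addition to the pyranone of 11 with ring opening, or 11 may polymerise before it is intercepted. The fallback sets out from 12 and 11 and comes back to the route at 15 by way of 13, which is isolated this time. Methoxyacetone 12 is silylated under equilibrating conditions (TMSCl, Et3N, DMF, 80 °C) to (Z)-1-methoxy-2-(trimethylsilyloxy)prop-1-ene F1, which is distilled so that the regiochemistry of the donor is fixed and checked before the C–C bond is made. Mukaiyama–Michael addition of F1 to 11 (TiCl4, CH2Cl2, −78 °C, then aq. NaHCO3) should give diketone 13 without any amine. Acid-catalysed aldol cyclodehydration (TsOH·H2O, toluene, reflux with azeotropic removal of water) then closes ring B to 15. Both operations are known reaction types, and the same two bonds are formed.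

Step 4. The Grignard reagent may add to the pyranone (at C2 or C4) in competition with the amide, the released hydroxylamine may add to the enone during the quench, or the vinyl ketone may polymerise on concentration; 11 should in any case be used without storage. The fallback sets out from 7 and comes back at 11 without an organomagnesium reagent. Acid hydrolysis (aq. HCl, AcOH, 80 °C) should give 3,7,8-trimethoxy-4-oxo-4H-chromene-2-carboxylic acid F2. Oxalyl chloride with catalytic DMF in CH2Cl2 converts it into 3,7,8-trimethoxy-4-oxo-4H-chromene-2-carbonyl chloride F3. Stille acylation of F3 with tributyl(vinyl)stannane (PdCl2(PPh3)2 as a precatalyst of divalent palladium, toluene, 60 °C) delivers 11 under neutral conditions.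

Step 6. Palladation at the hindered methoxy-bearing carbon may be slow, and the electron-rich phenol may be degraded by prolonged heating under O2. The fallback sets out from 15 and comes back at 17. Soft enolisation (TMSOTf, Et3N, CH2Cl2, 0 °C) should give the silyl dienol ether 3,7,8-trimethoxy-2-[4-methoxy-3-(trimethylsilyloxy)cyclohexa-1,3-dien-1-yl]-4H-chromen-4-one F4; a regioisomeric dienol ether would lead to the same arene. DDQ (1.1 equiv, CH2Cl2, rt) aromatises the cyclohexadiene by hydride abstraction to 3,7,8-trimethoxy-2-[4-methoxy-3-(trimethylsilyloxy)phenyl]-4H-chromen-4-one F5, in which the phenol stays masked until the oxidant is consumed. Treatment with 1 M HCl in THF at rt removes the silyl group and gives 17.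

**Further compounds**

F1 | step 5 | (Z)-1-methoxy-2-(trimethylsilyloxy)prop-1-ene | CO/C=C(/C)O[Si](C)(C)C
F2 | step 4 | 3,7,8-trimethoxy-4-oxo-4H-chromene-2-carboxylic acid | OC(=O)c1oc2c(OC)c(OC)ccc2c(=O)c1OC
F3 | step 4 | 3,7,8-trimethoxy-4-oxo-4H-chromene-2-carbonyl chloride | ClC(=O)c1oc2c(OC)c(OC)ccc2c(=O)c1OC
F4 | step 6 | 3,7,8-trimethoxy-2-[4-methoxy-3-(trimethylsilyloxy)cyclohexa-1,3-dien-1-yl]-4H-chromen-4-one | COC1=C(O[Si](C)(C)C)C=C(c2oc3c(OC)c(OC)ccc3c(=O)c2OC)CC1
F5 | step 6 | 3,7,8-trimethoxy-2-[4-methoxy-3-(trimethylsilyloxy)phenyl]-4H-chromen-4-one | COc1ccc(-c2oc3c(OC)c(OC)ccc3c(=O)c2OC)cc1O[Si](C)(C)C
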